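**Assumptions.** The target has no stereocenters and is achiral, so no enantiocontrol is needed. 2-Methylphloroglucinol and 2,4,6-trihydroxyacetophenone are taken as commercial. Both rings come from commercial aromatic precursors, so no ring-closing step is used.

**Retrosynthesis**
1. Aspidin AB is disconnected at the benzylic CH2–C bond into an acylphloroglucinol ortho-quinone methide equivalent (a Mannich base, **12**) and 6-acetylfilicinic acid (**10**). Using a Mannich base avoids homodimer mixtures, because each partner has only one nucleophilic or electrophilic site.
2. Mannich base **12** comes from ketone **8**. Ketone **8** is made from 2-methylphloroglucinol (**1**) by Friedel–Crafts butyrylation, 4,6-di-O-benzylation (the hindered 2-OH stays free), O-methylation of that hindered OH, and hydrogenolysis.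
3. The filicinic-acid ring **10** is formed by dearomatizing gem-dimethylation of phloracetophenone (**9**).

**Step 1**
Reactants: **1** 2-methylbenzene-1,3,5-triol (2-methylphloroglucinol); **2** butyric acid
Product: **3** 1-(2,4,6-trihydroxy-3-methylphenyl)butan-1-one
Conditions: BF3·OEt2, 90 °C, N2, 2 h
Reagents that add atoms: butyric acid, CCCC(=O)O
Why: Friedel–Crafts C-acylation; the two free ring positions of **1** are equivalent, so there is one regioisomer, and the acyl group deactivates the ring against a second acylation.

**Step 2**
Reactants: **3**; **4** benzyl bromide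
Product: **5** 1-(4,6-bis(benzyloxy)-2-hydroxy-3-methylphenyl)butan-1-one
Conditions: BnBr (2.1 equiv), K2CO3, acetone, reflux
Reagents that add atoms: BnBr, BrCc1ccccc1
Why: Williamson O-alkylation. The 4-OH (para to the acyl group, most acidic) and the unhindered, chelated 6-OH react first, while the 2-OH, flanked by the acyl group and the C-methyl and hydrogen-bonded to the C=O, is left. This is the usual outcome when 2,4,6-trihydroxy-3-methylacyl-benzenes are dialkylated.

**Step 3**
Reactants: **5**; **6** methyl iodide
Product: **7** 1-(4,6-bis(benzyloxy)-2-methoxy-3-methylphenyl)butan-1-one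
Conditions: MeI (3 equiv), K2CO3, DMF, 50 °C
Reagents that add atoms: MeI, CI
Why: O-methylation of the only free phenol, which sets the OMe next to both the acyl group and the C-methyl as in the target.

**Step 4**
Reactants: **7**
Product: **8** 1-(4,6-dihydroxy-2-methoxy-3-methylphenyl)butan-1-one
Conditions: H2 (1 atm), 10% Pd/C, EtOAc, rt, 2 h
Reagents that add atoms: none
Why: Hydrogenolysis of the two benzyl ethers; the aryl ketone, OMe and aryl-CH3 survive short, neutral hydrogenolysis.

**Step 5** (parallel branch)
Reactants: **9** 2,4,6-trihydroxyacetophenone (phloracetophenone); **6** methyl iodide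
Product: **10** 6-acetyl-2,2-dimethylcyclohexane-1,3,5-trione (2-acetylfilicinic acid, drawn as the enol)
Conditions: MeI (2.2 equiv), NaOMe (4 equiv), MeOH, 0 °C to rt, then aq. HCl
Reagents that add atoms: MeI, CI
Why: Exhaustive C-methylation of a phloroglucinol enolate dearomatizes the ring. Both methyls go onto one of the two equivalent ring CH positions, giving the CMe2 flanked by two carbonyls, with the acetyl-bearing carbon next to a carbonyl that is itself next to CMe2, as in the target. The remaining CH2 is the future bridging carbon.

**Step 6**
Reactants: **8**; **11** Eschenmoser's salt (dimethylmethyleneiminium iodide)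
Product: **12** 1-(3-((dimethylamino)methyl)-4,6-dihydroxy... named as: 1-{3-[(dimethylamino)methyl]-2,4-dihydroxy-6-methoxy-5-methylphenyl}butan-1-one
Conditions: Eschenmoser's salt (1.1 equiv), MeCN, rt, 12 h; sat. NaHCO3 workup
Reagents that add atoms: Eschenmoser's salt, C[N+](C)=C.[I-]
Why: Mannich aminomethylation (electrophilic aromatic substitution) at the only free ring carbon of **8**, which lies between two OH groups and para to the OMe.

**Step 7**
Reactants: **12**; **10**
Product: **13** aspidin AB
Conditions: toluene, 110 °C, 6 h; then 1 M HCl
Reagents that add atoms: none (Me2NH is lost)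
Why: Thermal loss of Me2NH from the phenolic Mannich base gives an ortho-quinone methide, which is trapped by the enolized triketone at its unsubstituted CH2 (oxa-Michael-type conjugate C-alkylation, Mannich-base/o-QM coupling). No stereocenter is formed.

**Compound list**

| No. | Name | SMILES | Role |
|---|---|---|---|
| 1 | 2-Methylphloroglucinol | Cc1c(O)cc(O)cc1O | starting material |
| 2 | Butyric acid | CCCC(=O)O | starting material |
| 3 | 1-(2,4,6-Trihydroxy-3-methylphenyl)butan-1-one | CCCC(=O)c1c(O)c(C)c(O)cc1O | intermediate |
| 4 | Benzyl bromide | BrCc1ccccc1 | starting material |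
| 5 | 1-(4,6-Bis(benzyloxy)-2-hydroxy-3-methylphenyl)butan-1-one | CCCC(=O)c1c(OCc2ccccc2)cc(OCc2ccccc2)c(C)c1O | intermediate |
| 6 | Methyl iodide | CI | starting material |
| 7 | 1-(4,6-Bis(benzyloxy)-2-methoxy-3-methylphenyl)butan-1-one | CCCC(=O)c1c(OCc2ccccc2)cc(OCc2ccccc2)c(C)c1OC | intermediate |
| 8 | 1-(4,6-Dihydroxy-2-methoxy-3-methylphenyl)butan-1-one | CCCC(=O)c1c(O)cc(O)c(C)c1OC | intermediate |
| 9 | 2,4,6-Trihydroxyacetophenone | CC(=O)c1c(O)cc(O)cc1O | starting material |
| 10 | 6-Acetyl-2,2-dimethylcyclohexane-1,3,5-trione (enol form) | CC(=O)C1=C(O)CC(=O)C(C)(C)C1=O | intermediate |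
| 11 | Eschenmoser's salt | C[N+](C)=C.[I-] | starting material |
| 12 | Mannich base of **8** | CCCC(=O)c1c(O)c(CN(C)C)c(O)c(C)c1OC | intermediate |
| 13 | Aspidin AB (C23H28O8, achiral) | CCCC(=O)c1c(O)c(CC2=C(O)C(C)(C)C(=O)C(C(C)=O)=C2O)c(O)c(C)c1OC | target |

**Totals.** There are 7 steps in all. The longest linear sequence is 6 steps (1→3→5→7→8→12→13); step 5 runs in parallel.

**Three steps most likely to fail**
1. **Step 5, gem-dimethylation.** It can give mono-, tetra- or O-methylated mixtures. Fallback: build the ring by Dieckmann/Claisen cyclization of methyl 2,2-dimethyl-3,5-dioxohexanoate to filicinic acid, then C-acetylate (AcCl, then DMAP O→C rearrangement).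
2. **Step 2, selective 4,6-dibenzylation.** The hindered 2-OH might also react, or only a mono-ether might form. Fallback: start from 1,3,5-trimethoxybenzene, C-methylate it (n-BuLi, MeI), acylate it (Friedel–Crafts butyrylation), and remove two OMe groups with a Lewis acid (BCl3 or AlCl3) to reach **8**.
3. **Step 7, o-QM coupling.** Alkylation may occur at the wrong carbon of the triketone (C6 instead of C4), or the o-QM may decompose. Fallback: run a three-component Knoevenagel/Michael sequence instead, in which **10** and paraformaldehyde form the 4-methylene triketone in situ and **8** adds to it.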